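Assumption: the SMILES is read as the (2R)-2-methylbutanoate of (−)-lariciresinol, (2R,3S,4S) in the oxolane ring; (2R)-2-methylbutanoic acid and (4R)-4-benzyl-1,3-oxazolidin-2-one are bought as single enantiomers.

## Retrosynthetic overview

1. Target ⇒ (−)-lariciresinol + (2R)-2-methylbutanoic acid, by esterification of the only aliphatic hydroxyl (phenols left free).
2. (−)-Lariciresinol ⇒ C2-symmetric (−)-pinoresinol bis(benzyl ether): cleaving either benzylic C–O bond of the furofuran gives the same product and unveils the CH2OH and the benzyl group together.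
3. Furofuran ⇒ cis-fused dilactone of the same skeleton, by reduction of both lactone carbonyls to CH2 without opening a ring.
4. Dilactone ⇒ succinyl bis-imide + 2 × O-benzylvanillin: one-flask double syn-aldol and double lactonisation makes two C–C bonds, two C–O bonds and all four stereocentres.
5. Ring order: rings A and B (both γ-lactones) close together in step 2, both are reduced to oxolanes in step 3, ring B is opened in step 4, and ring A is the oxolane of the target. The arenes are bought.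

## Route

Step 1
Reactants: 1 succinyl chloride; 2 (4R)-4-benzyl-1,3-oxazolidin-2-one (2.1 equiv)
Product: 3 1,4-bis[(4R)-4-benzyl-2-oxo-1,3-oxazolidin-3-yl]butane-1,4-dione
Conditions: 2, n-BuLi (2.05 equiv), THF, −78 °C; then 1, −78 → 0 °C
Reagents that add atoms: none
Why: N-acylation of the lithiated oxazolidinone by both acid chloride groups (imide formation); no stereocentre is made or touched.

Step 2
Reactants: 3 1,4-bis[(4R)-4-benzyl-2-oxo-1,3-oxazolidin-3-yl]butane-1,4-dione; 4 4-(benzyloxy)-3-methoxybenzaldehyde (2.4 equiv)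
Product: 6 (3R,3aR,6R,6aR)-3,6-bis[4-(benzyloxy)-3-methoxyphenyl]tetrahydro-1H,3H-furo[3,4-c]furan-1,4-dione, via bis-aldol adduct 5 (not isolated)
Conditions: Bu2BOTf (2.3 equiv), i-Pr2NEt (2.6 equiv), CH2Cl2, 0 °C; 4, −78 → 0 °C; pH 7 buffer/MeOH/30% H2O2, 0 °C; crude 5, DMAP (0.2 equiv), CH2Cl2, rt
Reagents that add atoms: none
Why: Proposed new method: soft enolisation of both imide arms gives the bis-(Z)-dibutylboron enolate (a diene-diolate like the known succinate dianions); each arm adds to the aldehyde through a closed Zimmerman–Traxler chair on the face away from the benzyl group of its own (R)-auxiliary (Evans syn-aldol), setting 2R,3R at the succinate carbons and R at both carbinols. Each carbinol oxygen then acylates the distal imide carbonyl (5-exo acyl transfer, oxazolidinone leaves), and only the C2-symmetric diastereomer can close twice to the cis-fused dilactone. The closest known reactions are the Evans aldol–lactonisation of succinate half-ester imides to paraconic lactones and the double aldol–lactonisation of succinamide dianions.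

Step 3
Reactants: 6 (3R,3aR,6R,6aR)-3,6-bis[4-(benzyloxy)-3-methoxyphenyl]tetrahydro-1H,3H-furo[3,4-c]furan-1,4-dione
Product: 8 (1R,3aS,4R,6aS)-1,4-bis[4-(benzyloxy)-3-methoxyphenyl]tetrahydro-1H,3H-furo[3,4-c]furan, via bis-lactol 7 (not isolated)
Conditions: i-Bu2AlH (2.3 equiv), CH2Cl2, −78 °C; then Et3SiH (5 equiv), BF3·OEt2 (3 equiv), −78 → −30 °C, same flask
Reagents that add atoms: none
Why: i-Bu2AlH stops at the bis-lactol at −78 °C and BF3·OEt2 then ionises the hemiacetal carbons to oxocarbenium ions that Et3SiH reduces (lactone-to-cyclic-ether reduction by ionic hydrogenation), so no stereocentre is touched and both rings survive as oxolanes; the bridgehead descriptors change from R to S only because of the priority change.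

Step 4
Reactants: 8 (1R,3aS,4R,6aS)-1,4-bis[4-(benzyloxy)-3-methoxyphenyl]tetrahydro-1H,3H-furo[3,4-c]furan
Product: 10 (−)-lariciresinol [4-{(2R,3S,4S)-4-(4-hydroxy-3-methoxybenzyl)-3-(hydroxymethyl)oxolan-2-yl}-2-methoxyphenol], via (−)-pinoresinol 9 (not isolated)
Conditions: H2 (1 atm), 10% Pd/C, EtOAc/MeOH 1:1, rt; stopped after uptake of 3 equiv H2
Reagents that add atoms: none
Why: Catalytic hydrogenolysis removes the two aryl benzyl ethers first and then cleaves one of the two symmetry-equivalent, strained benzylic C–O bonds of the furofuran, turning one ArCH–O into ArCH2 and freeing the CH2OH; the three remaining stereocentres are not touched, and the monocyclic product is expected to react somewhat more slowly.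

Step 5
Reactants: 10 (−)-lariciresinol; 11 (2R)-2-methylbutanoic acid (1.2 equiv)
Product: 12 [(2R,3S,4S)-2-(4-hydroxy-3-methoxyphenyl)-4-(4-hydroxy-3-methoxybenzyl)oxolan-3-yl]methyl (2R)-2-methylbutanoate
Conditions: PPh3 (1.3 equiv), DIAD (1.3 equiv), THF, 0 °C → rt
Reagents that add atoms: none
Why: Mitsunobu esterification: only the primary aliphatic hydroxyl forms the alkoxyphosphonium ion, and the carboxylate of 11 (pKa about 5) attacks it in preference to the phenols (pKa about 10); the CH2 carbon is not stereogenic and the α-centre of the acid is never enolised, so the (R)-ester forms with all four stereocentres intact.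

## Compound list

1 | succinyl chloride | O=C(Cl)CCC(=O)Cl | starting material
2 | (4R)-4-benzyl-1,3-oxazolidin-2-one | O=C1N[C@H](Cc2ccccc2)CO1 | starting material
3 | 1,4-bis[(4R)-4-benzyl-2-oxo-1,3-oxazolidin-3-yl]butane-1,4-dione | O=C(CCC(=O)N1[C@H](Cc2ccccc2)COC1=O)N1[C@H](Cc2ccccc2)COC1=O | intermediate
4 | 4-(benzyloxy)-3-methoxybenzaldehyde | O=Cc1ccc(OCc2ccccc2)c(OC)c1 | starting material
5 | (2R,3R)-1,4-bis[(4R)-4-benzyl-2-oxo-1,3-oxazolidin-3-yl]-2,3-bis{(R)-[4-(benzyloxy)-3-methoxyphenyl](hydroxy)methyl}butane-1,4-dione | O=C(N1[C@H](Cc2ccccc2)COC1=O)[C@@H]([C@@H](O)c1ccc(OCc2ccccc2)c(OC)c1)[C@H]([C@@H](O)c1ccc(OCc2ccccc2)c(OC)c1)C(=O)N1[C@H](Cc2ccccc2)COC1=O | intermediate (not isolated)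
6 | (3R,3aR,6R,6aR)-3,6-bis[4-(benzyloxy)-3-methoxyphenyl]tetrahydro-1H,3H-furo[3,4-c]furan-1,4-dione | O=C1O[C@@H](c2ccc(OCc3ccccc3)c(OC)c2)[C@@H]2C(=O)O[C@@H](c3ccc(OCc4ccccc4)c(OC)c3)[C@H]12 | intermediate
7 | (3R,3aR,6R,6aR)-3,6-bis[4-(benzyloxy)-3-methoxyphenyl]tetrahydro-1H,3H-furo[3,4-c]furan-1,4-diol (anomer mixture) | OC1O[C@@H](c2ccc(OCc3ccccc3)c(OC)c2)[C@@H]2C(O)O[C@@H](c3ccc(OCc4ccccc4)c(OC)c3)[C@H]12 | intermediate (not isolated)
8 | (1R,3aS,4R,6aS)-1,4-bis[4-(benzyloxy)-3-methoxyphenyl]tetrahydro-1H,3H-furo[3,4-c]furan, the bis(benzyl ether) of (−)-pinoresinol | C1O[C@@H](c2ccc(OCc3ccccc3)c(OC)c2)[C@@H]2CO[C@@H](c3ccc(OCc4ccccc4)c(OC)c3)[C@H]12 | intermediate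
9 | (−)-pinoresinol, 4,4'-[(1R,3aS,4R,6aS)-tetrahydro-1H,3H-furo[3,4-c]furan-1,4-diyl]bis(2-methoxyphenol) | C1O[C@@H](c2ccc(O)c(OC)c2)[C@@H]2CO[C@@H](c3ccc(O)c(OC)c3)[C@H]12 | intermediate (not isolated)
10 | (−)-lariciresinol, 4-{(2R,3S,4S)-4-(4-hydroxy-3-methoxybenzyl)-3-(hydroxymethyl)oxolan-2-yl}-2-methoxyphenol | OC[C@@H]1[C@H](Cc2ccc(O)c(OC)c2)CO[C@H]1c1ccc(O)c(OC)c1 | intermediate
11 | (2R)-2-methylbutanoic acid | CC[C@@H](C)C(=O)O | starting material
12 | [(2R,3S,4S)-2-(4-hydroxy-3-methoxyphenyl)-4-(4-hydroxy-3-methoxybenzyl)oxolan-3-yl]methyl (2R)-2-methylbutanoate | CC[C@@H](C)C(=O)OC[C@@H]1[C@H](Cc2ccc(O)c(OC)c2)CO[C@H]1c1ccc(O)c(OC)c1 | target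

## Step count and risk

Total step count: 5. Longest linear sequence: 5.

The three steps most likely to fail:

Step 2 (double aldol and double lactonisation; bis-enolisation or the second aldol may not go). The fallback sets out from 2 and comes back at 8, replacing steps 2 and 3. Acylate 2 with commercial 3-[4-(benzyloxy)-3-methoxyphenyl]propanoic acid (pivaloyl chloride, Et3N, LiCl, THF) to (4R)-4-benzyl-3-{3-[4-(benzyloxy)-3-methoxyphenyl]propanoyl}-1,3-oxazolidin-2-one F1. Oxidative homocoupling of its enolate (LDA, THF, −78 °C, then TiCl4) joins two molecules at the α-carbons under auxiliary control to (2S,3S)-1,4-bis[(4R)-4-benzyl-2-oxo-1,3-oxazolidin-3-yl]-2,3-bis[4-(benzyloxy)-3-methoxybenzyl]butane-1,4-dione F2. LiBH4 in THF/MeOH removes both auxiliaries to give (2S,3S)-2,3-bis[4-(benzyloxy)-3-methoxybenzyl]butane-1,4-diol F3. DDQ (2.2 equiv, CH2Cl2, 0 °C) then abstracts hydride from each electron-rich benzylic CH2, and each cation is trapped 5-exo by the hydroxymethyl group of the other half, closing both oxolane rings in one flask to 8.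

Step 4 (hydrogenolysis may not stop at the mono-opened stage). The fallback sets out from 8 and comes back at 12, changing both the ring-opening mechanism and the order of the endgame. Et3SiH (1.1 equiv) and BF3·OEt2 in CH2Cl2 at −78 → −40 °C ionise one strained benzylic C–O bond and deliver one hydride, the amount of silane limiting over-reduction, to give {(2R,3S,4S)-2-[4-(benzyloxy)-3-methoxyphenyl]-4-[4-(benzyloxy)-3-methoxybenzyl]oxolan-3-yl}methanol F4. Its only hydroxyl is acylated with 11 (EDC·HCl, DMAP, CH2Cl2) to {(2R,3S,4S)-2-[4-(benzyloxy)-3-methoxyphenyl]-4-[4-(benzyloxy)-3-methoxybenzyl]oxolan-3-yl}methyl (2R)-2-methylbutanoate F5. A brief hydrogenolysis (10% Pd/C, H2 1 atm, EtOAc, rt, minutes) removes the two aryl benzyl ethers, which go much faster than the monocyclic benzylic ether, and gives 12.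

Step 5 (phenol alkylation or poor conversion in the Mitsunobu reaction). The fallback sets out from 10 and 11 and comes back at 12, moving from activation of the alcohol to an enzyme-bound acyl donor. Convert 11 into ethenyl (2R)-2-methylbutanoate F6 (vinyl acetate as solvent, Pd(OAc)2 cat., KOH cat., rt). Acylate 10 with F6 over immobilised Candida antarctica lipase B in tert-butyl methyl ether/acetone at 40 °C; the lipase acylates the primary aliphatic hydroxyl and leaves phenols alone, and the vinyl alcohol released tautomerises, which makes the transfer irreversible and gives 12.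

Further compounds

F1 | step 2 | (4R)-4-benzyl-3-{3-[4-(benzyloxy)-3-methoxyphenyl]propanoyl}-1,3-oxazolidin-2-one | O=C(CCc1ccc(OCc2ccccc2)c(OC)c1)N1[C@H](Cc2ccccc2)COC1=O
F2 | step 2 | (2S,3S)-1,4-bis[(4R)-4-benzyl-2-oxo-1,3-oxazolidin-3-yl]-2,3-bis[4-(benzyloxy)-3-methoxybenzyl]butane-1,4-dione | O=C(N1[C@H](Cc2ccccc2)COC1=O)[C@@H](Cc1ccc(OCc2ccccc2)c(OC)c1)[C@H](Cc1ccc(OCc2ccccc2)c(OC)c1)C(=O)N1[C@H](Cc2ccccc2)COC1=O
F3 | step 2 | (2S,3S)-2,3-bis[4-(benzyloxy)-3-methoxybenzyl]butane-1,4-diol | OC[C@@H](Cc1ccc(OCc2ccccc2)c(OC)c1)[C@H](Cc1ccc(OCc2ccccc2)c(OC)c1)CO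
F4 | step 4 | {(2R,3S,4S)-2-[4-(benzyloxy)-3-methoxyphenyl]-4-[4-(benzyloxy)-3-methoxybenzyl]oxolan-3-yl}methanol | OC[C@@H]1[C@H](Cc2ccc(OCc3ccccc3)c(OC)c2)CO[C@H]1c1ccc(OCc2ccccc2)c(OC)c1
F5 | step 4 | {(2R,3S,4S)-2-[4-(benzyloxy)-3-methoxyphenyl]-4-[4-(benzyloxy)-3-methoxybenzyl]oxolan-3-yl}methyl (2R)-2-methylbutanoate | CC[C@@H](C)C(=O)OC[C@@H]1[C@H](Cc2ccc(OCc3ccccc3)c(OC)c2)CO[C@H]1c1ccc(OCc2ccccc2)c(OC)c1
F6 | step 5 | ethenyl (2R)-2-methylbutanoate | CC[C@@H](C)C(=O)OC=C
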